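**Plan**

Numbering used here: lactone C1(=O), C2=C3 (C3 carries CH2OH), stereocentre C4, chain C5–C19; C7 carries CH2OH, C11 and C15 carry CH3, C19 carries CH3 and CH2OH.
Retrosynthesis: (a) the three O–Si bonds; (b) C11–C12, giving the alkenyl iodide at C11 and the N-acyloxyphthalimide of the acid whose α-carbon is C12 (carboxyl carbon lost as CO2); (c) right half: lactone O–C1 and C2=C3 (ketene ylide on an α-hydroxy ketone), C4–C5 (hydrazone alkylation), C5–C6 (Stille), C7–C8 with C6–I (carbomagnesiation of prop-2-yn-1-ol), C11–I (hydrozirconation); (d) left half: C12–C13 (enolate alkylation of geranyl bromide) and the C19 CH2–O bond (SeO2).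
Forward: the C6–C11 enyne is built first, C5 is added, the alkyne becomes the (E)-alkenyl iodide, C4 arrives with the three-carbon ketone unit, and the butenolide (the only ring, O–C1–C2=C3–C4) is closed last in this half by intramolecular Wittig olefination; the left half comes from geranyl bromide in five steps; the halves are joined at C11–C12 and desilylated.
Stereochemistry: C4 (R) from the RAMP auxiliary; C6=C7 from anti-carbomagnesiation followed by retentive iodination and Stille coupling; C10=C11 from syn-hydrozirconation; C14=C15 from geranyl bromide; C18=C19 from (E)-selective SeO2 oxidation.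
Enabling feature: C12 is an unfunctionalised primary CH2 between C13H2 and the methyl-bearing sp2 carbon C11 of the C10=C11 olefin, so C12 can be the primary radical of an acid one carbon longer and C11 an alkenyl iodide coupled by nickel with retention; the neutral reductive medium spares the base-labile C4–H of the butenolide ring, whose C2=C3 bond has a fully substituted β-carbon (C3).

Key step: step 17

Remark: RAMP alkylation of the dioxanone hydrazone is taken to give the (R)-configured α-carbon, the mirror image of the established SAMP outcome; the C=N geometry of hydrazone 16 is immaterial and left undefined.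

**Route**

Step 1
Reactants: 1 pent-3-yn-1-ol
Product: 2 5-bromopent-2-yne
Conditions: CBr4, PPh3, CH2Cl2, 0 °C to rt
Reagents that add atoms: carbon tetrabromide, BrC(Br)(Br)Br
Why: Appel bromination should convert the primary alcohol into the bromide by SN2 displacement of the alkoxyphosphonium ion without touching the internal alkyne.

Step 2
Reactants: 2 5-bromopent-2-yne; 3 prop-2-yn-1-ol
Product: 6 (Z)-3-iodo-2-(pent-3-yn-1-yl)prop-2-en-1-ol, via pent-3-yn-1-ylmagnesium bromide 4 (not isolated), via alkenylmagnesium alkoxide 5 (not isolated)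
Conditions: 2 (3 equiv), Mg, Et2O, rt; then 3 (1 equiv), CuI (10 mol%), Et2O, –10 °C to rt; then I2, THF, –30 °C to 0 °C
Reagents that add atoms: iodine, II
Why: Copper-catalysed anti-carbomagnesiation of the propargylic alkoxide should place the alkyl group on the carbinol-bearing alkyne carbon and magnesium on the terminal carbon inside an oxygen chelate, so iodinolysis with retention gives the iodide cis to CH2OH and fixes the C6=C7 geometry.

Step 3
Reactants: 6 (Z)-3-iodo-2-(pent-3-yn-1-yl)prop-2-en-1-ol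
Product: 7 tert-butyl{[(Z)-3-iodo-2-(pent-3-yn-1-yl)prop-2-en-1-yl]oxy}dimethylsilane
Conditions: TBSCl, imidazole, CH2Cl2, 0 °C to rt
Reagents that add atoms: tert-butyldimethylsilyl chloride, CC(C)(C)[Si](C)(C)Cl
Why: Standard silylation of a primary allylic alcohol should protect it for the palladium coupling and the later azaenolate alkylation.

Step 4
Reactants: 7 tert-butyl{[(Z)-3-iodo-2-(pent-3-yn-1-yl)prop-2-en-1-yl]oxy}dimethylsilane
Product: 8 (Z)-3-{[(tert-butyldimethylsilyl)oxy]methyl}oct-2-en-6-yn-1-ol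
Conditions: Bu3SnCH2OH (1.3 equiv), Pd(PPh3)4 (5 mol%), 1,4-dioxane, 90 °C
Reagents that add atoms: (tributylstannyl)methanol, CCCC[Sn](CCCC)(CCCC)CO
Why: Stille hydroxymethylation of the alkenyl iodide should proceed with retention of the olefin geometry under neutral conditions, so the new C5 carbinol is installed cis to CH2OTBS without silyl migration.

Step 5
Reactants: 8 (Z)-3-{[(tert-butyldimethylsilyl)oxy]methyl}oct-2-en-6-yn-1-ol
Product: 10 (2Z,6E)-3-{[(tert-butyldimethylsilyl)oxy]methyl}-7-iodoocta-2,6-dien-1-ol, via alkenylzirconocene 9 (not isolated)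
Conditions: Cp2Zr(H)Cl (3.5 equiv), THF, rt to 45 °C; then I2, THF, 0 °C
Reagents that add atoms: iodine, II
Why: Hydrozirconation–iodination: syn addition of Zr–H to the 2-alkyne, equilibrated by the excess Cp2Zr(H)Cl towards zirconium on the less hindered methyl-bearing carbon, and iodinolysis with retention should give the (E)-alkenyl iodide that fixes the C10=C11 geometry.

Step 6
Reactants: 10 (2Z,6E)-3-{[(tert-butyldimethylsilyl)oxy]methyl}-7-iodoocta-2,6-dien-1-ol
Product: 11 (2Z,6E)-1-bromo-3-{[(tert-butyldimethylsilyl)oxy]methyl}-7-iodoocta-2,6-diene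
Conditions: CBr4, PPh3, CH2Cl2, –20 °C to 0 °C
Reagents that add atoms: carbon tetrabromide, BrC(Br)(Br)Br
Why: Appel bromination of the primary allylic alcohol should occur by direct SN2 substitution without allylic transposition and leave the silyl ether and the alkenyl iodide intact.

Step 7
Reactants: 12 2,2-dimethyl-1,3-dioxan-5-one; 13 (R)-1-amino-2-(methoxymethyl)pyrrolidine (RAMP)
Product: 14 (R)-N-(2,2-dimethyl-1,3-dioxan-5-ylidene)-2-(methoxymethyl)pyrrolidin-1-amine
Conditions: benzene, 4 Å molecular sieves, reflux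
Reagents that add atoms: none
Why: Hydrazone condensation of the ketone with the chiral hydrazine should give the auxiliary-bearing substrate for asymmetric alkylation.

Step 8
Reactants: 14 (R)-N-(2,2-dimethyl-1,3-dioxan-5-ylidene)-2-(methoxymethyl)pyrrolidin-1-amine; 11 (2Z,6E)-1-bromo-3-{[(tert-butyldimethylsilyl)oxy]methyl}-7-iodoocta-2,6-diene
Product: 16 RAMP hydrazone of (R)-4-[(2Z,6E)-3-{[(tert-butyldimethylsilyl)oxy]methyl}-7-iodoocta-2,6-dien-1-yl]-2,2-dimethyl-1,3-dioxan-5-one, via lithium azaenolate 15 (not isolated)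
Conditions: t-BuLi (1.0 equiv), THF, –78 °C; then 11, –100 °C to rt
Reagents that add atoms: none
Why: RAMP-hydrazone alkylation (Enders method): the chelated lithium azaenolate should be alkylated by the allylic bromide in an SN2 reaction on the face not shielded by the methoxymethylpyrrolidine, which sets C4 as (R).

Step 9
Reactants: 16 RAMP hydrazone of (R)-4-[(2Z,6E)-3-{[(tert-butyldimethylsilyl)oxy]methyl}-7-iodoocta-2,6-dien-1-yl]-2,2-dimethyl-1,3-dioxan-5-one
Product: 18 (3R,5Z,9E)-1,3-dihydroxy-6-(hydroxymethyl)-10-iodoundeca-5,9-dien-2-one, via dioxanone 17 (not isolated)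
Conditions: sat. aq. oxalic acid, Et2O, rt; then 1 M aq. HCl, THF, rt
Reagents that add atoms: water, O
Why: Two-phase oxalic acid hydrolysis of the hydrazone (which should leave the α-stereocentre intact) followed by acid-catalysed cleavage of the acetonide and the silyl ether should free the α,α'-dihydroxy ketone.

Step 10
Reactants: 18 (3R,5Z,9E)-1,3-dihydroxy-6-(hydroxymethyl)-10-iodoundeca-5,9-dien-2-one
Product: 19 (3R,5Z,9E)-1-[(tert-butyldimethylsilyl)oxy]-6-{[(tert-butyldimethylsilyl)oxy]methyl}-3-hydroxy-10-iodoundeca-5,9-dien-2-one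
Conditions: TBSCl (2.2 equiv), imidazole, CH2Cl2/DMF, –20 °C to 0 °C
Reagents that add atoms: tert-butyldimethylsilyl chloride, CC(C)(C)[Si](C)(C)Cl
Why: Chemoselective silylation: the two primary hydroxyls should react much faster than the hindered secondary α-ketol hydroxyl, which must stay free for the lactone closure.

Step 11
Reactants: 19 (3R,5Z,9E)-1-[(tert-butyldimethylsilyl)oxy]-6-{[(tert-butyldimethylsilyl)oxy]methyl}-3-hydroxy-10-iodoundeca-5,9-dien-2-one
Product: 21 (R)-4-{[(tert-butyldimethylsilyl)oxy]methyl}-5-[(2Z,6E)-3-{[(tert-butyldimethylsilyl)oxy]methyl}-7-iodoocta-2,6-dien-1-yl]furan-2(5H)-one, via phosphorane ester 20 (not isolated)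
Conditions: Ph3P=C=C=O (1.3 equiv), toluene, 80 °C
Reagents that add atoms: (triphenylphosphoranylidene)ketene, O=C=C=P(c1ccccc1)(c1ccccc1)c1ccccc1
Why: Tandem acylation and intramolecular Wittig olefination (Bestmann ylide butenolide synthesis): the C4 hydroxyl should add to the ketene ylide and the stabilised ylide so formed should condense with the neighbouring ketone to close the unsaturated five-membered lactone with C4 unchanged.

Step 12
Reactants: 22 geranyl bromide, (E)-1-bromo-3,7-dimethylocta-2,6-diene; 23 ethyl acetate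
Product: 25 ethyl (E)-5,9-dimethyldeca-4,8-dienoate, via lithium enolate 24 (not isolated)
Conditions: LiN(i-Pr)2 (lithium diisopropylamide), THF, –78 °C, then 23; then 22, DMPU, –78 °C to –30 °C
Reagents that add atoms: none
Why: Ester enolate alkylation: SN2 attack of lithio ethyl acetate on the primary allylic bromide should give the chain-extended ester with the (E)-C14=C15 olefin unchanged.

Step 13
Reactants: 25 ethyl (E)-5,9-dimethyldeca-4,8-dienoate
Product: 26 ethyl (4E,8E)-10-hydroxy-5,9-dimethyldeca-4,8-dienoate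
Conditions: SeO2 (0.2 equiv), t-BuOOH (2 equiv), salicylic acid (0.1 equiv), CH2Cl2, rt
Reagents that add atoms: tert-butyl hydroperoxide (terminal oxidant, turns over SeO2), CC(C)(C)OO
Why: Allylic oxidation with SeO2 (ene reaction then [2,3]-sigmatropic shift) should hydroxylate the (E)-methyl group of the terminal, least hindered trisubstituted olefin and give the (E)-allylic alcohol.

Step 14
Reactants: 26 ethyl (4E,8E)-10-hydroxy-5,9-dimethyldeca-4,8-dienoate
Product: 27 ethyl (4E,8E)-10-[(tert-butyldimethylsilyl)oxy]-5,9-dimethyldeca-4,8-dienoate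
Conditions: TBSCl, imidazole, DMF, 0 °C to rt
Reagents that add atoms: tert-butyldimethylsilyl chloride, CC(C)(C)[Si](C)(C)Cl
Why: Standard silylation of the primary allylic alcohol should keep it from acylating the active ester made in step 16.

Step 15
Reactants: 27 ethyl (4E,8E)-10-[(tert-butyldimethylsilyl)oxy]-5,9-dimethyldeca-4,8-dienoate
Product: 28 (4E,8E)-10-[(tert-butyldimethylsilyl)oxy]-5,9-dimethyldeca-4,8-dienoic acid
Conditions: LiOH, THF/MeOH/H2O, rt; then dilute aq. HCl to pH 4, 0 °C
Reagents that add atoms: lithium hydroxide, [Li+].[OH-]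
Why: Saponification of the ethyl ester should proceed under conditions that a primary TBS ether tolerates.

Step 16
Reactants: 28 (4E,8E)-10-[(tert-butyldimethylsilyl)oxy]-5,9-dimethyldeca-4,8-dienoic acid
Product: 29 1,3-dioxoisoindolin-2-yl (4E,8E)-10-[(tert-butyldimethylsilyl)oxy]-5,9-dimethyldeca-4,8-dienoate
Conditions: N-hydroxyphthalimide, N,N'-diisopropylcarbodiimide, DMAP (5 mol%), CH2Cl2, rt
Reagents that add atoms: N-hydroxyphthalimide, O=C1c2ccccc2C(=O)N1O
Why: Carbodiimide (Steglich-type) esterification should give the redox-active ester that turns the carboxyl group into a leaving group for radical generation.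

Step 17
Reactants: 21 (R)-4-{[(tert-butyldimethylsilyl)oxy]methyl}-5-[(2Z,6E)-3-{[(tert-butyldimethylsilyl)oxy]methyl}-7-iodoocta-2,6-dien-1-yl]furan-2(5H)-one; 29 1,3-dioxoisoindolin-2-yl (4E,8E)-10-[(tert-butyldimethylsilyl)oxy]-5,9-dimethyldeca-4,8-dienoate
Product: 30 (R)-4-{[(tert-butyldimethylsilyl)oxy]methyl}-5-[(2Z,6E,10E,14E)-16-[(tert-butyldimethylsilyl)oxy]-3-{[(tert-butyldimethylsilyl)oxy]methyl}-7,11,15-trimethylhexadeca-2,6,10,14-tetraen-1-yl]furan-2(5H)-one
Conditions: 21 (1 equiv), 29 (2 equiv), NiCl2·6H2O (20 mol%), 2,2'-bipyridine (20 mol%), AgNO3 (0.3 equiv, deposits silver nanoparticles on the cathode), LiCl, DMF, Mg anode, reticulated vitreous carbon cathode, constant current, undivided cell, rt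
Reagents that add atoms: none
Why: Nickel-electrocatalytic decarboxylative alkenylation: cathodically generated low-valent nickel–bipyridine should add oxidatively to the C11–I bond of 21 with retention, while single-electron reduction of the N-acyloxyphthalimide 29 releases CO2, phthalimide anion and the primary C12 radical, which the alkenylnickel species captures before reductive elimination from trivalent nickel forms the C11–C12 bond, the Mg anode supplying the electrons. The closest known reaction type is the silver-assisted nickel-electrocatalytic coupling of N-hydroxyphthalimide esters with alkenyl halides used to assemble polyene terpenoids. No ring is closed and no stereocentre is created, and C4 is untouched because the medium is neutral and non-basic. The step needs retention of the (E)-C10=C11 geometry, which the configurationally stable alkenylnickel intermediate should secure, and retention of the (E)-C14=C15 geometry of the homoallylic radical, which the high nickel loading is meant to secure by making radical capture faster than reversible 3-exo closure. The butenolide should survive because its β-carbon C3 is fully substituted, which slows Giese addition, and because the nickel- and silver-mediated reduction runs at a potential well short of direct enoate reduction.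

Step 18
Reactants: 30 (R)-4-{[(tert-butyldimethylsilyl)oxy]methyl}-5-[(2Z,6E,10E,14E)-16-[(tert-butyldimethylsilyl)oxy]-3-{[(tert-butyldimethylsilyl)oxy]methyl}-7,11,15-trimethylhexadeca-2,6,10,14-tetraen-1-yl]furan-2(5H)-one
Product: 31 Hippolide F, (R)-5-[(2Z,6E,10E,14E)-16-hydroxy-3-(hydroxymethyl)-7,11,15-trimethylhexadeca-2,6,10,14-tetraen-1-yl]-4-(hydroxymethyl)furan-2(5H)-one
Conditions: HF·pyridine, pyridine, THF, 0 °C to rt
Reagents that add atoms: none
Why: Fluoride-mediated cleavage of the three primary silyl ethers under buffered, non-basic conditions should leave the butenolide and its C4 stereocentre intact.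

**Compound list**

1 | pent-3-yn-1-ol | CC#CCCO | starting material
2 | 5-bromopent-2-yne | CC#CCCBr | intermediate
3 | prop-2-yn-1-ol | C#CCO | starting material
4 | pent-3-yn-1-ylmagnesium bromide | CC#CCC[Mg]Br | intermediate
5 | bromomagnesium (Z)-3-(bromomagnesio)-2-(pent-3-yn-1-yl)prop-2-en-1-olate | CC#CCC/C(CO[Mg]Br)=C/[Mg]Br | intermediate
6 | (Z)-3-iodo-2-(pent-3-yn-1-yl)prop-2-en-1-ol | CC#CCC/C(CO)=C/I | intermediate
7 | tert-butyl{[(Z)-3-iodo-2-(pent-3-yn-1-yl)prop-2-en-1-yl]oxy}dimethylsilane | CC#CCC/C(CO[Si](C)(C)C(C)(C)C)=C/I | intermediate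
8 | (Z)-3-{[(tert-butyldimethylsilyl)oxy]methyl}oct-2-en-6-yn-1-ol | CC#CCC/C(CO[Si](C)(C)C(C)(C)C)=C/CO | intermediate
9 | C7-alkenyl(chloro)zirconocene of 8 as its chlorozirconocene alkoxide (cyclopentadienyl rings drawn σ-bound) | C/C(=C\CC/C(CO[Si](C)(C)C(C)(C)C)=C/CO[Zr](Cl)(C1C=CC=C1)C1C=CC=C1)[Zr](Cl)(C1C=CC=C1)C1C=CC=C1 | intermediate
10 | (2Z,6E)-3-{[(tert-butyldimethylsilyl)oxy]methyl}-7-iodoocta-2,6-dien-1-ol | C/C(I)=C\CC/C(CO[Si](C)(C)C(C)(C)C)=C/CO | intermediate
11 | (2Z,6E)-1-bromo-3-{[(tert-butyldimethylsilyl)oxy]methyl}-7-iodoocta-2,6-diene | C/C(I)=C\CC/C(CO[Si](C)(C)C(C)(C)C)=C/CBr | intermediate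
12 | 2,2-dimethyl-1,3-dioxan-5-one | CC1(C)OCC(=O)CO1 | starting material
13 | (R)-1-amino-2-(methoxymethyl)pyrrolidine (RAMP) | COC[C@H]1CCCN1N | starting material
14 | (R)-N-(2,2-dimethyl-1,3-dioxan-5-ylidene)-2-(methoxymethyl)pyrrolidin-1-amine | COC[C@H]1CCCN1N=C1COC(C)(C)OC1 | intermediate
15 | lithium azaenolate of 14 | COC[C@H]1CCCN1N([Li])C1=COC(C)(C)OC1 | intermediate
16 | RAMP hydrazone of (R)-4-[(2Z,6E)-3-{[(tert-butyldimethylsilyl)oxy]methyl}-7-iodoocta-2,6-dien-1-yl]-2,2-dimethyl-1,3-dioxan-5-one | COC[C@H]1CCCN1N=C1COC(C)(C)O[C@@H]1C/C=C(\CO[Si](C)(C)C(C)(C)C)CC/C=C(\C)I | intermediate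
17 | (R)-4-[(2Z,6E)-3-{[(tert-butyldimethylsilyl)oxy]methyl}-7-iodoocta-2,6-dien-1-yl]-2,2-dimethyl-1,3-dioxan-5-one | CC1(C)OCC(=O)[C@@H](C/C=C(\CO[Si](C)(C)C(C)(C)C)CC/C=C(\C)I)O1 | intermediate
18 | (3R,5Z,9E)-1,3-dihydroxy-6-(hydroxymethyl)-10-iodoundeca-5,9-dien-2-one | OCC(=O)[C@H](O)C/C=C(\CO)CC/C=C(\C)I | intermediate
19 | (3R,5Z,9E)-1-[(tert-butyldimethylsilyl)oxy]-6-{[(tert-butyldimethylsilyl)oxy]methyl}-3-hydroxy-10-iodoundeca-5,9-dien-2-one | CC(C)(C)[Si](C)(C)OCC(=O)[C@H](O)C/C=C(\CO[Si](C)(C)C(C)(C)C)CC/C=C(\C)I | intermediate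
20 | (triphenylphosphoranylidene)acetate ester of 19 at the C3 hydroxyl | CC(C)(C)[Si](C)(C)OCC(=O)[C@H](OC(=O)C=P(c1ccccc1)(c1ccccc1)c1ccccc1)C/C=C(\CO[Si](C)(C)C(C)(C)C)CC/C=C(\C)I | intermediate
21 | (R)-4-{[(tert-butyldimethylsilyl)oxy]methyl}-5-[(2Z,6E)-3-{[(tert-butyldimethylsilyl)oxy]methyl}-7-iodoocta-2,6-dien-1-yl]furan-2(5H)-one | C/C(I)=C\CC/C(=C/C[C@H]1OC(=O)C=C1CO[Si](C)(C)C(C)(C)C)CO[Si](C)(C)C(C)(C)C | intermediate
22 | geranyl bromide, (E)-1-bromo-3,7-dimethylocta-2,6-diene | CC(C)=CCC/C(C)=C/CBr | starting material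
23 | ethyl acetate | CCOC(C)=O | starting material
24 | lithium enolate of ethyl acetate | C=C(OCC)O[Li] | intermediate
25 | ethyl (E)-5,9-dimethyldeca-4,8-dienoate | CCOC(=O)CC/C=C(\C)CCC=C(C)C | intermediate
26 | ethyl (4E,8E)-10-hydroxy-5,9-dimethyldeca-4,8-dienoate | CCOC(=O)CC/C=C(\C)CC/C=C(\C)CO | intermediate
27 | ethyl (4E,8E)-10-[(tert-butyldimethylsilyl)oxy]-5,9-dimethyldeca-4,8-dienoate | CCOC(=O)CC/C=C(\C)CC/C=C(\C)CO[Si](C)(C)C(C)(C)C | intermediate
28 | (4E,8E)-10-[(tert-butyldimethylsilyl)oxy]-5,9-dimethyldeca-4,8-dienoic acid | OC(=O)CC/C=C(\C)CC/C=C(\C)CO[Si](C)(C)C(C)(C)C | intermediate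
29 | 1,3-dioxoisoindolin-2-yl (4E,8E)-10-[(tert-butyldimethylsilyl)oxy]-5,9-dimethyldeca-4,8-dienoate | O=C(CC/C=C(\C)CC/C=C(\C)CO[Si](C)(C)C(C)(C)C)ON1C(=O)c2ccccc2C1=O | intermediate
30 | tris-TBS ether of Hippolide F, (R)-4-{[(tert-butyldimethylsilyl)oxy]methyl}-5-[(2Z,6E,10E,14E)-16-[(tert-butyldimethylsilyl)oxy]-3-{[(tert-butyldimethylsilyl)oxy]methyl}-7,11,15-trimethylhexadeca-2,6,10,14-tetraen-1-yl]furan-2(5H)-one | C/C(=C\CC/C(C)=C/CC/C(C)=C/CC/C(=C/C[C@H]1OC(=O)C=C1CO[Si](C)(C)C(C)(C)C)CO[Si](C)(C)C(C)(C)C)CO[Si](C)(C)C(C)(C)C | intermediate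
31 | Hippolide F, (R)-5-[(2Z,6E,10E,14E)-16-hydroxy-3-(hydroxymethyl)-7,11,15-trimethylhexadeca-2,6,10,14-tetraen-1-yl]-4-(hydroxymethyl)furan-2(5H)-one | C/C(=C\CC/C(C)=C/CC/C(C)=C/CC/C(=C/C[C@H]1OC(=O)C=C1CO)CO)CO | target

**Count**

Total steps: 18. Longest linear sequence: 12 steps (steps 1–6, 8–11, 17 and 18).

**Steps most likely to fail, with fallbacks**

Step 17. What may go wrong: erosion of the (E)-C14=C15 geometry through reversible 3-exo closure of the homoallylic C12 radical before nickel captures it; slow oxidative addition at the hindered, methyl-substituted C11–I bond, so that the radical is reduced or dimerises; competing cathodic reduction of the butenolide. The fallback replaces radical capture by a two-electron Negishi coupling; it sets out from acid 28 and alkenyl iodide 21 and comes back to the route at 30. Acid 28 would be esterified (N-hydroxypyridine-2-thione, N,N'-dicyclohexylcarbodiimide, CH2Cl2, dark) to 2-thioxopyridin-1(2H)-yl (4E,8E)-10-[(tert-butyldimethylsilyl)oxy]-5,9-dimethyldeca-4,8-dienoate F1. Photolysis of F1 with CHI3 (Barton iododecarboxylation, in which iodine transfer to the radical is far faster than ring closure) would give tert-butyl{[(2E,6E)-9-iodo-2,6-dimethylnona-2,6-dien-1-yl]oxy}dimethylsilane F2. Zinc insertion (Zn dust, DMA, 40 °C) would give {(3E,7E)-9-[(tert-butyldimethylsilyl)oxy]-4,8-dimethylnona-3,7-dien-1-yl}zinc iodide F3, and palladium-catalysed coupling of F3 with 21 (Pd(t-Bu3P)2, THF/DMA, rt) would give 30.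

Step 5. What may go wrong: incomplete regiocontrol of the Zr–H addition, because both alkyne substituents are unbranched, leading to an alkenyl iodide regioisomer that is hard to remove. The fallback fixes the regiochemistry with a silyl group on the alkyne instead of relying on sterics; it sets out from 3 and comes back to the route at 10. Commercial (4-bromobut-1-yn-1-yl)trimethylsilane would be converted (Mg, Et2O) into [4-(trimethylsilyl)but-3-yn-1-yl]magnesium bromide F4 and used as in step 2 to give, through bromomagnesium (Z)-3-(bromomagnesio)-2-[4-(trimethylsilyl)but-3-yn-1-yl]prop-2-en-1-olate F5, (Z)-3-iodo-2-[4-(trimethylsilyl)but-3-yn-1-yl]prop-2-en-1-ol F6. Silylation as in step 3 would give tert-butyl({(Z)-3-iodo-2-[4-(trimethylsilyl)but-3-yn-1-yl]prop-2-en-1-yl}oxy)dimethylsilane F7, and Stille hydroxymethylation as in step 4 would give (Z)-3-{[(tert-butyldimethylsilyl)oxy]methyl}-7-(trimethylsilyl)hept-2-en-6-yn-1-ol F8. Trans-hydroalumination of the silylalkyne (i-Bu2AlH, heptane, 50 °C), which places aluminium regiospecifically on the silicon-bearing carbon, would give the alkenylalane F9. MeLi would convert it into the lithium alanate F10, and MeI would alkylate this with retention to (2Z,6E)-3-{[(tert-butyldimethylsilyl)oxy]methyl}-7-(trimethylsilyl)octa-2,6-dien-1-ol F11. Iododesilylation with retention (N-iodosuccinimide, (CF3)2CHOH, 0 °C) would give 10.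

Step 11. What may go wrong: epimerisation at C4, which is α to the ketone, under the basic ylide at 80 °C, or acylation of the hindered hydroxyl without ring closure. The fallback builds the lactone stepwise at low temperature by phosphonate chemistry; it sets out from 19 and comes back to the route at 21. Esterification of the free hydroxyl of 19 with diethylphosphonoacetic acid (EDC·HCl, DMAP, CH2Cl2, 0 °C) would give (3R,5Z,9E)-1-[(tert-butyldimethylsilyl)oxy]-6-{[(tert-butyldimethylsilyl)oxy]methyl}-10-iodo-2-oxoundeca-5,9-dien-3-yl 2-(diethoxyphosphoryl)acetate F12. Intramolecular Horner–Wadsworth–Emmons olefination under Masamune–Roush conditions (LiCl, i-Pr2NEt, MeCN, 0 °C to rt) would then close the butenolide 21.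

Further compounds
F1 | step 17 | 2-thioxopyridin-1(2H)-yl (4E,8E)-10-[(tert-butyldimethylsilyl)oxy]-5,9-dimethyldeca-4,8-dienoate | O=C(CC/C=C(\C)CC/C=C(\C)CO[Si](C)(C)C(C)(C)C)On1ccccc1=S
F2 | step 17 | tert-butyl{[(2E,6E)-9-iodo-2,6-dimethylnona-2,6-dien-1-yl]oxy}dimethylsilane | ICC/C=C(\C)CC/C=C(\C)CO[Si](C)(C)C(C)(C)C
F3 | step 17 | {(3E,7E)-9-[(tert-butyldimethylsilyl)oxy]-4,8-dimethylnona-3,7-dien-1-yl}zinc iodide | I[Zn]CC/C=C(\C)CC/C=C(\C)CO[Si](C)(C)C(C)(C)C
F4 | step 5 | [4-(trimethylsilyl)but-3-yn-1-yl]magnesium bromide | C[Si](C)(C)C#CCC[Mg]Br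
F5 | step 5 | bromomagnesium (Z)-3-(bromomagnesio)-2-[4-(trimethylsilyl)but-3-yn-1-yl]prop-2-en-1-olate | C[Si](C)(C)C#CCC/C(CO[Mg]Br)=C/[Mg]Br
F6 | step 5 | (Z)-3-iodo-2-[4-(trimethylsilyl)but-3-yn-1-yl]prop-2-en-1-ol | C[Si](C)(C)C#CCC/C(CO)=C/I
F7 | step 5 | tert-butyl({(Z)-3-iodo-2-[4-(trimethylsilyl)but-3-yn-1-yl]prop-2-en-1-yl}oxy)dimethylsilane | C[Si](C)(C)C#CCC/C(CO[Si](C)(C)C(C)(C)C)=C/I
F8 | step 5 | (Z)-3-{[(tert-butyldimethylsilyl)oxy]methyl}-7-(trimethylsilyl)hept-2-en-6-yn-1-ol | C[Si](C)(C)C#CCC/C(CO[Si](C)(C)C(C)(C)C)=C/CO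
F9 | step 5 | alkenylalane: C7-(diisobutylalumino) trans-hydroalumination adduct of F8 as its O-diisobutylaluminium alkoxide | CC(C)C[Al](CC(C)C)OC/C=C(\CO[Si](C)(C)C(C)(C)C)CC/C=C(/[Si](C)(C)C)[Al](CC(C)C)CC(C)C
F10 | step 5 | lithium alanate: lithium methyl ate complex of F9 at the alkenyl aluminium | [Li+].CC(C)C[Al-](C)(CC(C)C)/C(=C\CC/C(CO[Si](C)(C)C(C)(C)C)=C/CO[Al](CC(C)C)CC(C)C)[Si](C)(C)C
F11 | step 5 | (2Z,6E)-3-{[(tert-butyldimethylsilyl)oxy]methyl}-7-(trimethylsilyl)octa-2,6-dien-1-ol | C/C(=C\CC/C(CO[Si](C)(C)C(C)(C)C)=C/CO)[Si](C)(C)C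
F12 | step 11 | (3R,5Z,9E)-1-[(tert-butyldimethylsilyl)oxy]-6-{[(tert-butyldimethylsilyl)oxy]methyl}-10-iodo-2-oxoundeca-5,9-dien-3-yl 2-(diethoxyphosphoryl)acetate | CCOP(=O)(CC(=O)O[C@H](C/C=C(\CO[Si](C)(C)C(C)(C)C)CC/C=C(\C)I)C(=O)CO[Si](C)(C)C(C)(C)C)OCC
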